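**Retrosynthetic overview**

1. The strategy rests on the depside carbonyl: one carbon that joins C1 of ring B (the orsellinoyl ring, where C1 lies between the methyl-bearing C6 and the oxygenated C2) to the oxygen on C4 of ring A (the 2-heptyl-4,6-dihydroxybenzoic acid ring).
2. Both bonds to that carbon are cut together: a ring B aryl iodide, carbon monoxide and the free 4-hydroxyl of a ring A benzyl ester are joined by palladium-catalysed aryloxycarbonylation, and hydrogenolysis of three benzyl groups finishes the route.
3. Ring B partner: orcinol is dibenzylated and iodinated at the carbon ortho to methyl, which is the carbon that must carry the carbonyl.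
4. Ring A partner: 5-heptylresorcinol is carboxylated next to the heptyl chain and the acid is benzylated; the 6-hydroxyl stays free, hydrogen-bonded to the ester.
5. No ring is formed in the route; both benzene rings are purchased.

Key step: step 5

Remark: the target has no stereocentre, so no stereocontrol is needed; orcinol is assumed to be used in anhydrous form.

**Step 1**
Reactants: 1 orcinol; 2 benzyl bromide
Product: 3 1,3-bis(benzyloxy)-5-methylbenzene
Conditions: BnBr (2.3 equiv), K2CO3 (3 equiv), DMF, 60 °C
Reagents that add atoms: benzyl bromide, BrCc1ccccc1
Why: Williamson ether synthesis, in which both phenoxides of orcinol should be O-alkylated by the reactive benzylic bromide in a polar aprotic solvent.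

**Step 2**
Reactants: 3 1,3-bis(benzyloxy)-5-methylbenzene; 4 N-iodosuccinimide
Product: 5 1,5-bis(benzyloxy)-2-iodo-3-methylbenzene
Conditions: NIS (1.0 equiv), CF3CO2H (10 mol%), MeCN, 0 °C to rt, dark
Reagents that add atoms: N-iodosuccinimide, O=C1CCC(=O)N1I
Why: Electrophilic aromatic iodination, which should occur at the carbon ortho to methyl (para to one benzyloxy group, ortho to the other) because the alternative carbon between the two benzyloxy groups is more crowded, as is usual for orcinol diethers; one equivalent of NIS limits a second iodination.

**Step 3**
Reactants: 6 5-heptylresorcinol; 7 methyl magnesium carbonate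
Product: 9 2-heptyl-4,6-dihydroxybenzoic acid, via magnesium chelate 8 (not isolated)
Conditions: MeOMgOCO2Me (2 M in DMF, 4 equiv), 120 °C, N2; then cold 2 M HCl
Reagents that add atoms: methyl magnesium carbonate, COC(=O)O[Mg]OC
Why: Kolbe–Schmitt-type ortho-carboxylation, in which the reagent should deliver CO2 to the ring carbon next to the heptyl chain (ortho to one hydroxyl, para to the other) and the magnesium salicylate chelate 8 holds the carboxyl group until cold acid releases the free acid, as is established for 5-alkylresorcinols.

**Step 4**
Reactants: 9 2-heptyl-4,6-dihydroxybenzoic acid; 2 benzyl bromide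
Product: 10 benzyl 2-heptyl-4,6-dihydroxybenzoate
Conditions: BnBr (1.1 equiv), KHCO3 (1.2 equiv), DMF, rt
Reagents that add atoms: benzyl bromide, BrCc1ccccc1
Why: Chemoselective SN2 O-alkylation of a carboxylate, since KHCO3 deprotonates only the carboxylic acid and leaves both phenols protonated, and the mild temperature avoids decarboxylation.

**Step 5**
Reactants: 5 1,5-bis(benzyloxy)-2-iodo-3-methylbenzene; 10 benzyl 2-heptyl-4,6-dihydroxybenzoate (1.2 equiv); 11 carbon monoxide
Product: 12 benzyl 4-{[2,4-bis(benzyloxy)-6-methylbenzoyl]oxy}-2-heptyl-6-hydroxybenzoate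
Conditions: Pd(OAc)2 (5 mol%), Xantphos (7.5 mol%), CO (1 atm), Et3N (3 equiv), 4 Å molecular sieves, toluene, 90 °C
Reagents that add atoms: carbon monoxide, [C-]#[O+]
Why: Pd(OAc)2 and Xantphos give zerovalent palladium, which adds oxidatively to the C–I bond of 5; migratory insertion of CO then gives an aroyl complex of divalent palladium, and the triethylammonium phenoxide of 10 takes up the acyl group (exchange for iodide, then C–O reductive elimination), releasing ester 12 and regenerating zerovalent palladium while Et3N binds the HI. The closest known reaction type is the palladium-catalysed aryloxycarbonylation of aryl iodides and bromides with phenols under one atmosphere of CO with wide-bite-angle diphosphines. The step closes no ring and creates no stereocentre; it forms the aryl–C(=O) bond and the C(=O)–O bond of the depside. Site selectivity between the two hydroxyls of ring A is needed: the 6-hydroxyl is hydrogen-bonded to the benzyl ester carbonyl and crowded by it, so it is less acidic and less nucleophilic, whereas the 4-hydroxyl is para to the ester, more acidic and unhindered. Acyl capture must also outrun direct diaryl ether formation, which the CO atmosphere, the Xantphos ligand and the two ortho substituents of the aryl group (which slow direct C–O reductive elimination) should all favour. The benzyl ethers, the benzyl ester and the heptyl chain are inert under these conditions.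

**Step 6**
Reactants: 12 benzyl 4-{[2,4-bis(benzyloxy)-6-methylbenzoyl]oxy}-2-heptyl-6-hydroxybenzoate
Product: 13 4-[(2,4-dihydroxy-6-methylbenzoyl)oxy]-2-heptyl-6-hydroxybenzoic acid (CNP0227363.0)
Conditions: H2 (1 atm), 10% Pd/C, EtOAc, rt
Reagents that add atoms: none
Why: Catalytic hydrogenolysis of benzylic C–O bonds should cleave the two benzyl ethers and the benzyl ester under neutral conditions, while the depside aryl ester has no benzylic C–O bond and the alcohol-free solvent prevents transesterification.

**Compound list**

1 | orcinol (5-methylbenzene-1,3-diol) | Cc1cc(O)cc(O)c1 | starting material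
2 | benzyl bromide | BrCc1ccccc1 | starting material
3 | 1,3-bis(benzyloxy)-5-methylbenzene | Cc1cc(OCc2ccccc2)cc(OCc2ccccc2)c1 | intermediate
4 | N-iodosuccinimide | O=C1CCC(=O)N1I | starting material
5 | 1,5-bis(benzyloxy)-2-iodo-3-methylbenzene | Cc1cc(OCc2ccccc2)cc(OCc2ccccc2)c1I | intermediate
6 | 5-heptylresorcinol (5-heptylbenzene-1,3-diol) | CCCCCCCc1cc(O)cc(O)c1 | starting material
7 | methyl magnesium carbonate | COC(=O)O[Mg]OC | starting material
8 | magnesium chelate of 2-heptyl-4-hydroxy-6-oxidobenzoate (carboxylate oxygen and ortho-phenoxide oxygen on Mg, six-membered chelate) | CCCCCCCc1cc(O)cc2O[Mg]OC(=O)c12 | intermediate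
9 | 2-heptyl-4,6-dihydroxybenzoic acid | CCCCCCCc1cc(O)cc(O)c1C(=O)O | intermediate
10 | benzyl 2-heptyl-4,6-dihydroxybenzoate | CCCCCCCc1cc(O)cc(O)c1C(=O)OCc1ccccc1 | intermediate
11 | carbon monoxide | [C-]#[O+] | starting material
12 | benzyl 4-{[2,4-bis(benzyloxy)-6-methylbenzoyl]oxy}-2-heptyl-6-hydroxybenzoate | CCCCCCCc1cc(OC(=O)c2c(C)cc(OCc3ccccc3)cc2OCc2ccccc2)cc(O)c1C(=O)OCc1ccccc1 | intermediate
13 | 4-[(2,4-dihydroxy-6-methylbenzoyl)oxy]-2-heptyl-6-hydroxybenzoic acid | CCCCCCCc1cc(OC(=O)c2c(C)cc(O)cc2O)cc(O)c1C(=O)O | target

**Step count and risks**

Total step count: 6. Longest linear sequence: 4 steps (steps 1, 2, 5, 6 from orcinol, or steps 3, 4, 5, 6 from 5-heptylresorcinol).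

Steps most likely to fail:

Step 5. Acyl transfer from the hindered, doubly ortho-substituted aroyl palladium complex to the weakly nucleophilic phenol may be slow. Protodeiodination, hydrolysis of the acyl complex by traces of water, or acylation of the second hydroxyl could then compete. The fallback sets out from 5 and makes the ester bond by classical acylation instead of carbonylation. Iodine–magnesium exchange with iPrMgCl·LiCl in THF at 0 °C to rt should give [2,4-bis(benzyloxy)-6-methylphenyl]magnesium chloride F1. Carboxylation with CO2 and acidification with HCl should give 2,4-bis(benzyloxy)-6-methylbenzoic acid F2. Treatment of F2 and phenol 10 with (CF3CO)2O in toluene at rt should form 2,4-bis(benzyloxy)-6-methylbenzoic trifluoroacetic anhydride F3, which acylates the non-chelated 4-hydroxyl of 10. The fallback comes back to the route at 12.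

Step 3. Carboxylation may take place at the carbon between the two hydroxyls instead of the carbon next to the heptyl chain, and the electron-rich salicylic acid may lose CO2 during the hot reaction or the acidic work-up. The fallback sets out from 6 and introduces the carboxyl carbon as a formyl group. Vilsmeier–Haack formylation (POCl3, DMF, 0 °C to rt) should give (2-heptyl-4,6-dihydroxybenzylidene)dimethyliminium chloride F4. Hydrolysis with aqueous NaOAc should give 2-heptyl-4,6-dihydroxybenzaldehyde F5. Lindgren–Pinnick oxidation (NaClO2, NaH2PO4, H2NSO3H as hypochlorite scavenger, aqueous dioxane, 0 °C to rt) should then give the acid. The fallback comes back to the route at 9.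

Step 2. Iodination may be unselective between the carbon ortho to methyl and the carbon flanked by the two benzyloxy groups. A second iodination of the still-activated ring and acid-promoted iodine migration are also possible. The fallback sets out from 3 and installs the halogen by kinetically controlled, acid-free bromination followed by metal–halogen exchange. NBS in MeCN at 0 °C should give 1,5-bis(benzyloxy)-2-bromo-3-methylbenzene F6. Bromine–lithium exchange with n-BuLi in THF at −78 °C should give [2,4-bis(benzyloxy)-6-methylphenyl]lithium F7, which is quenched with I2 at −78 °C. The fallback comes back to the route at 5.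

**Further compounds**

F1 | step 5 | [2,4-bis(benzyloxy)-6-methylphenyl]magnesium chloride | Cc1cc(OCc2ccccc2)cc(OCc2ccccc2)c1[Mg]Cl
F2 | step 5 | 2,4-bis(benzyloxy)-6-methylbenzoic acid | Cc1cc(OCc2ccccc2)cc(OCc2ccccc2)c1C(=O)O
F3 | step 5 | 2,4-bis(benzyloxy)-6-methylbenzoic trifluoroacetic anhydride | Cc1cc(OCc2ccccc2)cc(OCc2ccccc2)c1C(=O)OC(=O)C(F)(F)F
F4 | step 3 | (2-heptyl-4,6-dihydroxybenzylidene)dimethyliminium chloride | CCCCCCCc1cc(O)cc(O)c1C=[N+](C)C.[Cl-]
F5 | step 3 | 2-heptyl-4,6-dihydroxybenzaldehyde | CCCCCCCc1cc(O)cc(O)c1C=O
F6 | step 2 | 1,5-bis(benzyloxy)-2-bromo-3-methylbenzene | Cc1cc(OCc2ccccc2)cc(OCc2ccccc2)c1Br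
F7 | step 2 | [2,4-bis(benzyloxy)-6-methylphenyl]lithium | Cc1cc(OCc2ccccc2)cc(OCc2ccccc2)c1[Li]
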